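**Plan**

Side chain locants run from C1' (the OCH2 carbon) to C11' (the carbinol carbon) and are used for every intermediate; coumarin atoms are O1 to C8a.
Retrosynthetic cuts: the two ester C–O bonds, the C9'–O bond of the 9',10'-diol (back to an oxirane), the C9'–O and C10'–O bonds of that oxirane (back to the 9'E alkene), the O7–C1' aryl ether bond, the C8'–C9' bond and the C8'–O bond of an oxidised geranyl acetate.
Forward order: geranyl acetate is oxygenated and brominated at C8', joined to 2-methylbut-3-yn-2-ol (C9' to C11'), reduced to the triene diol, etherified at O7 of purchased 5,7-dihydroxycoumarin and pivaloylated at O5. The oxirane across C9'/C10' is the only ring made; it is opened at C9' and both esters are then removed.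
Enabling feature: the tertiary C11' hydroxyl sits next to the diol carbons C10' and C9', so in the triene it is allylic to C9'=C10' alone. The C2'=C3' and C6'=C7' alkenes and the C3=C4 bond of the pyranone ring have no hydroxyl neighbour.
Stereochemistry: 2'E comes from geranyl acetate, 6'E from the SeO2 oxidation, 9'E from trans-hydroalumination. C9' and C10' are set together as (9'S,10'R) by ligand-controlled oxygen transfer, and SN2 opening at C9' inverts that centre to give (9'R,10'R).

Key step: step 7

Assumption: the (R,R)-bishydroxamic acid is taken to be the ligand antipode that leads to the (9'S,10'R)-oxirane. The sense is to be checked on (E)-2-methylhex-3-en-2-ol first, and the (S,S)-ligand is used if it proves opposite.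
Remark: the 5-hydroxyl is masked as a pivalate because an aryl pivalate should resist ester exchange with hafnium and titanium alkoxides better than an aryl acetate. Compounds 1, 4 and 8 are purchased.

**Route**

Step 1
Reactants: 1 geranyl acetate
Product: 2 (2E,6E)-8-hydroxy-3,7-dimethylocta-2,6-dien-1-yl acetate
Conditions: SeO2 (0.5 equiv), tBuOOH (70% aq., 3 equiv), salicylic acid (0.1 equiv), CH2Cl2, rt
Reagents that add atoms: SeO2, O=[Se]=O (delivers the oxygen); tert-butyl hydroperoxide, CC(C)(C)OO (terminal oxidant that restores SeO2)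
Why: Riley allylic oxidation, in which the ene reaction takes place at the electron-rich distal C6'=C7' alkene (C2'=C3' is deactivated by the allylic acetate) and the following [2,3]-sigmatropic shift puts oxygen on the (E)-methyl group, so the 6'E geometry of the new allylic alcohol is set by the mechanism.

Step 2
Reactants: 2 (2E,6E)-8-hydroxy-3,7-dimethylocta-2,6-dien-1-yl acetate
Product: 3 (2E,6E)-8-bromo-3,7-dimethylocta-2,6-dien-1-yl acetate
Conditions: CBr4 (1.2 equiv), PPh3 (1.3 equiv), CH2Cl2, 0 °C
Reagents that add atoms: carbon tetrabromide, BrC(Br)(Br)Br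
Why: Appel reaction, in which the primary allylic hydroxyl is activated as an alkoxyphosphonium ion and displaced by bromide at C8' under neutral conditions that leave the acetate and both alkene geometries intact.

Step 3
Reactants: 3 (2E,6E)-8-bromo-3,7-dimethylocta-2,6-dien-1-yl acetate; 4 2-methylbut-3-yn-2-ol
Product: 5 (2E,6E)-11-hydroxy-3,7,11-trimethyldodeca-2,6-dien-9-yn-1-yl acetate
Conditions: CuI (10 mol%), nBu4NBr (10 mol%), K2CO3 (2 equiv), 4 (1.3 equiv), DMF, rt
Reagents that add atoms: none
Why: Copper-catalysed allyl–alkynyl coupling, in which the alkynylcopper species (monovalent copper) formed from 4 and carbonate should substitute the primary allylic bromide at its less hindered terminus C8' to make the C8'–C9' bond with the 6'E geometry retained, while the weak base leaves the acetate and the free tertiary hydroxyl alone.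

Step 4
Reactants: 5 (2E,6E)-11-hydroxy-3,7,11-trimethyldodeca-2,6-dien-9-yn-1-yl acetate
Product: 7 (2E,6E,9E)-3,7,11-trimethyldodeca-2,6,9-triene-1,11-diol, via dienyne diol 6 (not isolated)
Conditions: LiAlH4 (3 equiv), THF, 0 °C then reflux; aq. potassium sodium tartrate (KNaC4H4O6) work-up
Reagents that add atoms: none
Why: LiAlH4 first cleaves the acetate and then the C11' alkoxyaluminium hydride delivers hydride to C10' with aluminium ending on C9' (trans-hydroalumination of a propargylic alcohol), so protonolysis on work-up should give only the 9'E alkene while the isolated trisubstituted alkenes are inert to hydride.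

Step 5
Reactants: 7 (2E,6E,9E)-3,7,11-trimethyldodeca-2,6,9-triene-1,11-diol; 8 5,7-dihydroxycoumarin
Product: 9 5-hydroxy-7-[(2E,6E,9E)-11-hydroxy-3,7,11-trimethyldodeca-2,6,9-trienyloxy]coumarin
Conditions: 8 (1.5 equiv), PPh3 (1.2 equiv), DIAD (1.2 equiv, slow addition), THF, 0 °C to rt
Reagents that add atoms: none
Why: Mitsunobu reaction, in which only the primary allylic hydroxyl of 7 forms an alkoxyphosphonium ion (the tertiary one is too hindered) and should be displaced at C1' by the 7-phenoxide of 8, the 7-hydroxyl being expected to be the more acidic (para to the electron-withdrawing C4=C3–C2=O unit of the pyranone ring) and the less hindered (the 5-hydroxyl is peri to C4–H), with the excess of 8 holding back double alkylation.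

Step 6
Reactants: 9 5-hydroxy-7-[(2E,6E,9E)-11-hydroxy-3,7,11-trimethyldodeca-2,6,9-trienyloxy]coumarin
Product: 10 5-pivaloyloxy-7-[(2E,6E,9E)-11-hydroxy-3,7,11-trimethyldodeca-2,6,9-trienyloxy]coumarin
Conditions: PivCl (1.2 equiv), Et3N (1.5 equiv), CH2Cl2, 0 °C
Reagents that add atoms: pivaloyl chloride, CC(C)(C)C(Cl)=O
Why: Base-mediated O-acylation, in which the acidic 5-phenol is acylated while the tertiary allylic alcohol is too hindered to react at 0 °C, so the only remaining metal-binding phenol is masked before the hafnium and titanium steps.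

Step 7
Reactants: 10 5-pivaloyloxy-7-[(2E,6E,9E)-11-hydroxy-3,7,11-trimethyldodeca-2,6,9-trienyloxy]coumarin
Product: 11 5-pivaloyloxy-7-[(2E,6E,9S,10R)-9,10-epoxy-11-hydroxy-3,7,11-trimethyldodeca-2,6-dienyloxy]coumarin
Conditions: Hf(OtBu)4 (20 mol%), (R,R)-N,N'-dihydroxy-N,N'-bis(diphenylacetyl)cyclohexane-1,2-diamine (22 mol%), DMPU (1 equiv), cumene hydroperoxide (2 equiv), toluene, 0 °C to rt
Reagents that add atoms: cumene hydroperoxide, CC(C)(OO)c1ccccc1
Why: The C11' hydroxyl exchanges onto the tetravalent hafnium centre of the Hf(OtBu)4–bishydroxamate complex, cumene hydroperoxide binds to the same metal, and the activated peroxide oxygen is passed to the C9'=C10' π bond held beside it, so that the C9'–O and C10'–O bonds form in one concerted step. The closest known reaction type is the alkoxide-directed metal alkylperoxide epoxidation of allylic alcohols (the Sharpless epoxidation and its bishydroxamate variants for tertiary allylic alcohols). The oxirane, the only ring closed, arises by [2+1] oxygen-atom transfer to the alkene and not by stepwise ring closure, so the addition is suprafacial and the 9'E geometry becomes the trans relationship of C8' and C11' on the ring. The absolute configuration of both new centres, (9'S,10'R), is fixed by the C2-symmetric ligand, which exposes one enantiotopic face of the alkene to the bound peroxide; the substrate is achiral, so there is no mismatch to overcome. The step needs site selectivity among the C2'=C3', C6'=C7' and C9'=C10' alkenes and the pyranone C3=C4 bond, and this is secured because only C9'=C10' is allylic to a free hydroxyl while the one competing ligand, the 5-phenol, is masked as its pivalate.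

Step 8
Reactants: 11 5-pivaloyloxy-7-[(2E,6E,9S,10R)-9,10-epoxy-11-hydroxy-3,7,11-trimethyldodeca-2,6-dienyloxy]coumarin
Product: 12 5-pivaloyloxy-7-[(2E,6E,9R,10R)-9-benzoyloxy-10,11-dihydroxy-3,7,11-trimethyldodeca-2,6-dienyloxy]coumarin
Conditions: Ti(OiPr)4 (1.5 equiv), PhCO2H (1.5 equiv), CH2Cl2, rt; aq. tartaric acid work-up
Reagents that add atoms: benzoic acid, OC(=O)c1ccccc1
Why: Titanium-mediated opening of a 2,3-epoxy alcohol by a carboxylic acid, in which the C11' alkoxide anchors tetravalent titanium and benzoate is delivered in SN2 fashion to C9', the oxirane carbon remote from the quaternary carbinol (C10' is neopentyl-like and inductively deactivated), so C9' is inverted from S to R while C10' keeps its oxygen and its R configuration, and a later benzoyl shift between O9' and O10' would touch neither centre.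

Step 9
Reactants: 12 5-pivaloyloxy-7-[(2E,6E,9R,10R)-9-benzoyloxy-10,11-dihydroxy-3,7,11-trimethyldodeca-2,6-dienyloxy]coumarin
Product: 13 5-hydroxy-7-[(2E,6E,9R,10R)-9,10,11-trihydroxy-3,7,11-trimethyldodeca-2,6-dienyloxy]coumarin (CNP0174708.3)
Conditions: K2CO3 (2 equiv), MeOH, 0 °C to rt; then AcOH (4 equiv)
Reagents that add atoms: none
Why: Base-mediated transesterification, in which methoxide from K2CO3 in methanol removes the secondary benzoate and the aryl pivalate without breaking a C–O bond at C9' or C10', the allylic aryl ether and the triol are inert, and the acetic acid quench re-closes any pyranone ring opened reversibly to the (Z)-coumarinate.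

**Compound list**

1 | geranyl acetate, (2E)-3,7-dimethylocta-2,6-dien-1-yl acetate | CC(=O)OC/C=C(\C)CCC=C(C)C | starting material
2 | (2E,6E)-8-hydroxy-3,7-dimethylocta-2,6-dien-1-yl acetate | CC(=O)OC/C=C(\C)CC/C=C(\C)CO | intermediate
3 | (2E,6E)-8-bromo-3,7-dimethylocta-2,6-dien-1-yl acetate | CC(=O)OC/C=C(\C)CC/C=C(\C)CBr | intermediate
4 | 2-methylbut-3-yn-2-ol | CC(C)(O)C#C | starting material
5 | (2E,6E)-11-hydroxy-3,7,11-trimethyldodeca-2,6-dien-9-yn-1-yl acetate | CC(=O)OC/C=C(\C)CC/C=C(\C)CC#CC(C)(C)O | intermediate
6 | (2E,6E)-3,7,11-trimethyldodeca-2,6-dien-9-yne-1,11-diol (present in the flask as its aluminium alkoxide) | OC/C=C(\C)CC/C=C(\C)CC#CC(C)(C)O | intermediate (not isolated)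
7 | (2E,6E,9E)-3,7,11-trimethyldodeca-2,6,9-triene-1,11-diol | OC/C=C(\C)CC/C=C(\C)C/C=C/C(C)(C)O | intermediate
8 | 5,7-dihydroxycoumarin | O=c1ccc2c(O)cc(O)cc2o1 | starting material
9 | 5-hydroxy-7-[(2E,6E,9E)-11-hydroxy-3,7,11-trimethyldodeca-2,6,9-trienyloxy]coumarin | Oc1cc(OC/C=C(\C)CC/C=C(\C)C/C=C/C(C)(C)O)cc2oc(=O)ccc12 | intermediate
10 | 5-pivaloyloxy-7-[(2E,6E,9E)-11-hydroxy-3,7,11-trimethyldodeca-2,6,9-trienyloxy]coumarin | CC(C)(C)C(=O)Oc1cc(OC/C=C(\C)CC/C=C(\C)C/C=C/C(C)(C)O)cc2oc(=O)ccc12 | intermediate
11 | 5-pivaloyloxy-7-[(2E,6E,9S,10R)-9,10-epoxy-11-hydroxy-3,7,11-trimethyldodeca-2,6-dienyloxy]coumarin | CC(C)(C)C(=O)Oc1cc(OC/C=C(\C)CC/C=C(\C)C[C@@H]3O[C@H]3C(C)(C)O)cc2oc(=O)ccc12 | intermediate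
12 | 5-pivaloyloxy-7-[(2E,6E,9R,10R)-9-benzoyloxy-10,11-dihydroxy-3,7,11-trimethyldodeca-2,6-dienyloxy]coumarin | CC(C)(C)C(=O)Oc1cc(OC/C=C(\C)CC/C=C(\C)C[C@@H](OC(=O)c3ccccc3)[C@@H](O)C(C)(C)O)cc2oc(=O)ccc12 | intermediate
13 | 5-hydroxy-7-[(2E,6E,9R,10R)-9,10,11-trihydroxy-3,7,11-trimethyldodeca-2,6-dienyloxy]coumarin (CNP0174708.3) | C/C(=C\COc1cc(O)c2ccc(=O)oc2c1)CC/C=C(\C)C[C@@H](O)[C@@H](O)C(C)(C)O | target

**Count and risks**

Total step count: 9. Longest linear sequence: 9 steps (1 to 13).

Steps most likely to fail:

1. Step 7. The risk is insufficient facial selectivity in the oxygen transfer to the E-disubstituted tertiary allylic alcohol, or stalled turnover if the coumarin ether competes for hafnium. The fallback sets out from 10 and gives up catalyst control for a separation of diastereomers. The C11' hydroxyl directs a non-enantioselective epoxidation with VO(acac)2 (tetravalent vanadium) and tBuOOH in CH2Cl2, which gives 11 together with its antipode, the (9'R,10'S)-epoxide F1. The mixture is opened under the conditions of step 8 with enantiopure (S)-2-methoxy-2-phenylacetic acid in place of benzoic acid. This turns the two series into the (9'R,10'R)-9'-ester F2 and the (9'S,10'S)-9'-ester F3, which are separated by chromatography or crystallisation. Methanolysis of F2 under the conditions of step 9 comes back to the route at 13.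

2. Step 8. The risk is benzoate attack at C10' instead of C9' (this would lower the enantiomeric purity, since the C10' pathway leads into the antipodal diol series), or failure of the hindered tertiary alkoxide to anchor titanium, or ester exchange at the pivalate. The fallback sets out from 11 and replaces metal-anchored delivery of an ester nucleophile by specific-acid-catalysed hydration (HClO4 cat., THF/H2O, 0 °C). Water attacks the protonated oxirane at C9' with inversion, the regiochemistry now resting on the inductive deactivation and steric shielding of C10' by the quaternary C11'. This gives the 5-pivaloyloxy triol F4 directly, and methanolysis as in step 9 comes back to the route at 13.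

3. Step 5. The risk is poor discrimination between the 5- and 7-hydroxyls of 8, or double alkylation. The fallback sets out from 7 and builds the pyranone ring after the ether bond. Mitsunobu etherification of 7 with 2,4,6-trihydroxybenzaldehyde, whose 4-hydroxyl is the only one not hydrogen-bonded to the formyl group, gives the 4-O-alkylated 2,6-dihydroxybenzaldehyde F5. Treatment with (triphenylphosphoranylidene)ketene, Ph3P=C=C=O, in toluene at 80 °C acylates one of the two equivalent ortho hydroxyls to give the aryl ester ylide F6 (not isolated). Its intramolecular Wittig reaction with the formyl group closes the lactone with the required Z geometry. Because the two ortho hydroxyls are equivalent, only the 5-hydroxy-7-alkoxy isomer can form, and the sequence comes back to the route at 9.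

**Further compounds**

F1 | step 7 | 5-pivaloyloxy-7-[(2E,6E,9R,10S)-9,10-epoxy-11-hydroxy-3,7,11-trimethyldodeca-2,6-dienyloxy]coumarin (antipode of 11) | CC(C)(C)C(=O)Oc1cc(OC/C=C(\C)CC/C=C(\C)C[C@H]3O[C@@H]3C(C)(C)O)cc2oc(=O)ccc12
F2 | step 7 | 5-pivaloyloxy-7-[(2E,6E,9R,10R)-10,11-dihydroxy-9-[(S)-2-methoxy-2-phenylacetoxy]-3,7,11-trimethyldodeca-2,6-dienyloxy]coumarin | CC(C)(C)C(=O)Oc1cc(OC/C=C(\C)CC/C=C(\C)C[C@@H](OC(=O)[C@@H](OC)c3ccccc3)[C@@H](O)C(C)(C)O)cc2oc(=O)ccc12
F3 | step 7 | 5-pivaloyloxy-7-[(2E,6E,9S,10S)-10,11-dihydroxy-9-[(S)-2-methoxy-2-phenylacetoxy]-3,7,11-trimethyldodeca-2,6-dienyloxy]coumarin | CC(C)(C)C(=O)Oc1cc(OC/C=C(\C)CC/C=C(\C)C[C@H](OC(=O)[C@@H](OC)c3ccccc3)[C@H](O)C(C)(C)O)cc2oc(=O)ccc12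
F4 | step 8 | 5-pivaloyloxy-7-[(2E,6E,9R,10R)-9,10,11-trihydroxy-3,7,11-trimethyldodeca-2,6-dienyloxy]coumarin | CC(C)(C)C(=O)Oc1cc(OC/C=C(\C)CC/C=C(\C)C[C@@H](O)[C@@H](O)C(C)(C)O)cc2oc(=O)ccc12
F5 | step 5 | 2,6-dihydroxy-4-[(2E,6E,9E)-11-hydroxy-3,7,11-trimethyldodeca-2,6,9-trienyloxy]benzaldehyde | O=Cc1c(O)cc(OC/C=C(\C)CC/C=C(\C)C/C=C/C(C)(C)O)cc1O
F6 | step 5 | 2-formyl-3-hydroxy-5-[(2E,6E,9E)-11-hydroxy-3,7,11-trimethyldodeca-2,6,9-trienyloxy]phenyl (triphenylphosphoranylidene)acetate | O=Cc1c(O)cc(OC/C=C(\C)CC/C=C(\C)C/C=C/C(C)(C)O)cc1OC(=O)C=P(c2ccccc2)(c2ccccc2)c2ccccc2
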